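**Plan**
1. Retrosynthesis: C8–OH, ArOH and the C5–C6 single bond are traced back to C8–OBn, ArOBn and a C5≡C6 triple bond (one hydrogenation undoes all three), and the acetyl group is taken off C2–O. The chain is then cut at C4–C5 into a 2-substituted oxetane and a terminal alkyne. The oxetane is cut at C3–C4 and C1–aryl, the alkyne at C6–C7 and C9–C10, both back to (S)-epichlorohydrin.
2. Enabling feature: the acetoxy oxygen on C2 stands 1,3 to C4, so O, C2, C3 and C4 can be closed as an oxetane whose only unsubstituted ring carbon is C4 and whose oxygen returns as the C2 hydroxyl. C5 is the terminal sp carbon of a homopropargylic ether (C5≡C6–C7–C8–O).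
3. Forward: aryl Grignard + epichlorohydrin → benzyloxirane → oxetane (left half); butyl Grignard + epichlorohydrin → pentyloxirane → acetylide opening → benzyl ether (right half). Acetylide opening of the oxetane joins the halves, the single free OH is acetylated, and one hydrogenation (alkyne → CH2CH2, two O-benzyl → OH) gives the target. The target has no ring to build; the oxetane is a temporary ring.
4. Stereochemistry: C2 (R) and C8 (S) are both the stereocentre of (S)-epichlorohydrin, used once in each half. No bond to either centre is broken afterwards; the S → R change at C2 in step 7 is a change of CIP priority only.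

Key step: step 7

Remark: chain carbons are numbered C1 (ArCH2) to C13 as in the tridecane name of the target; 3-bromo-5-methoxyphenol, (S)-epichlorohydrin, n-butylmagnesium bromide and lithium acetylide–ethylenediamine are taken as commercial.

Step 1
Reactants: 1 3-bromo-5-methoxyphenol
Product: 2 1-(benzyloxy)-3-bromo-5-methoxybenzene
Conditions: BnBr, K2CO3, DMF, rt
Reagents that add atoms: benzyl bromide, BrCc1ccccc1
Why: Williamson ether synthesis on the phenoxide masks the acidic phenol before Grignard formation, as a benzyl ether that the final hydrogenation removes.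

Step 2
Reactants: 2 1-(benzyloxy)-3-bromo-5-methoxybenzene; 3 (S)-epichlorohydrin
Product: 6 (S)-2-[3-(benzyloxy)-5-methoxybenzyl]oxirane, via arylmagnesium bromide 4 (not isolated), via chlorohydrin 5 (not isolated)
Conditions: Mg, I2 (cat.), THF, reflux; then 3, CuI (10 mol%), THF, −40 to 0 °C; aqueous work-up; crude 5, powdered NaOH, Et2O, rt
Reagents that add atoms: none
Why: Grignard formation, copper-catalysed epoxide opening at the unsubstituted ring carbon of 3 and 3-exo-tet intramolecular Williamson closure of the chlorohydrin give the epoxide, and the stereocentre of 3 is never a reaction site, so it is carried over unchanged as C2.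

Step 3
Reactants: 6 (S)-2-[3-(benzyloxy)-5-methoxybenzyl]oxirane
Product: 7 (S)-2-[3-(benzyloxy)-5-methoxybenzyl]oxetane
Conditions: Me3S(O)I, t-BuOK, t-BuOH, 70–80 °C
Reagents that add atoms: trimethylsulfoxonium iodide, C[S+](C)(C)=O.[I-]
Why: Corey–Chaykovsky-type ring expansion, in which dimethylsulfoxonium methylide opens the epoxide at its CH2 and the γ-oxido sulfoxonium closes by 4-exo-tet displacement of DMSO, adds C4 without touching the C2–O bond, so C2 keeps its configuration.

Step 4
Reactants: 3 (S)-epichlorohydrin
Product: 9 (S)-2-pentyloxirane, via chlorohydrin 8 (not isolated)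
Conditions: n-BuMgBr, CuI (10 mol%), THF, −40 to 0 °C; aqueous work-up; crude 8, powdered NaOH, Et2O, rt
Reagents that add atoms: n-butylmagnesium bromide, CCCC[Mg]Br
Why: the same copper-catalysed Grignard opening of the epoxide terminus and Williamson ring closure as in step 2 turn the stereocentre of 3 into C8 with no bond to it broken.

Step 5
Reactants: 9 (S)-2-pentyloxirane
Product: 10 (S)-non-1-yn-4-ol
Conditions: lithium acetylide–ethylenediamine complex, DMSO, 0 °C to rt; aqueous work-up
Reagents that add atoms: lithium acetylide–ethylenediamine complex, [Li]C#C.NCCN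
Why: SN2 alkynylation of a terminal epoxide at its CH2 adds C6 and C5 as a terminal alkyne and leaves C8 untouched.

Step 6
Reactants: 10 (S)-non-1-yn-4-ol
Product: 11 (S)-4-(benzyloxy)non-1-yne
Conditions: NaH, BnBr, Bu4NI (cat.), THF, 0 °C to rt
Reagents that add atoms: benzyl bromide, BrCc1ccccc1
Why: Williamson etherification of the alkoxide, which NaH forms in preference to the acetylide, masks C8–O with a group that survives n-BuLi and BF3 and leaves in the final hydrogenation.

Step 7
Reactants: 11 (S)-4-(benzyloxy)non-1-yne; 7 (S)-2-[3-(benzyloxy)-5-methoxybenzyl]oxetane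
Product: 13 (2R,8S)-8-(benzyloxy)-1-[3-(benzyloxy)-5-methoxyphenyl]tridec-5-yn-2-ol, via lithium acetylide 12 (not isolated)
Conditions: 11 (1.5 equiv), n-BuLi, THF, −78 °C; BF3·OEt2, −78 °C; then 7, −78 °C; aqueous work-up
Reagents that add atoms: none
Why: n-BuLi removes the only acidic proton of 11 to give lithium acetylide 12, which, with BF3 activating the oxetane oxygen, attacks the unsubstituted ring carbon C4 of 7 in an SN2 step that forms the C4–C5 bond and breaks C4–O, the strain of the four-membered ether driving the reaction at −78 °C. The closest known reaction type is the BF3-promoted alkynylation of epoxides and oxetanes by lithium acetylides (Yamaguchi–Hirao alkynylation). No ring is closed; the oxetane (O, C2, C3, C4) is opened and its oxygen returns as the C2 hydroxyl. No stereocentre is formed: C2 keeps its configuration because its C–O bond is not touched and C8 is a spectator, so the (2R,8S) pairing is fixed by the two building blocks. The step needs attack at C4 and not at C2, which the substrate secures because C4 is a primary CH2 whereas C2 is secondary, carries the arylmethyl group and has no benzylic stabilisation for an SN1-type opening. It also needs the C2 oxygen to emerge as the only free hydroxyl, which the benzyl ethers on C8–O and on the phenol secure.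

Step 8
Reactants: 13 (2R,8S)-8-(benzyloxy)-1-[3-(benzyloxy)-5-methoxyphenyl]tridec-5-yn-2-ol
Product: 14 (2R,8S)-8-(benzyloxy)-1-[3-(benzyloxy)-5-methoxyphenyl]tridec-5-yn-2-yl acetate
Conditions: Ac2O, pyridine, DMAP (cat.), CH2Cl2, rt
Reagents that add atoms: acetic anhydride, CC(=O)OC(C)=O
Why: DMAP-catalysed acyl transfer acetylates the only free hydroxyl in the molecule, so the acetate is placed on C2 without any selectivity problem and without change at the stereocentre.

Step 9
Reactants: 14 (2R,8S)-8-(benzyloxy)-1-[3-(benzyloxy)-5-methoxyphenyl]tridec-5-yn-2-yl acetate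
Product: 15 (2R,8S)-8-hydroxy-1-(3-hydroxy-5-methoxyphenyl)tridecan-2-yl acetate
Conditions: H2 (1 atm), Pd/C (10%), EtOAc/EtOH, rt
Reagents that add atoms: none
Why: heterogeneous catalytic hydrogenation should saturate the C5≡C6 bond and cleave both O-benzyl bonds by hydrogenolysis, while the homobenzylic acetate, the aryl methyl ether and both stereocentres are inert under these neutral conditions.

**Compound list**
1 | 3-bromo-5-methoxyphenol | COc1cc(O)cc(Br)c1 | starting material
2 | 1-(benzyloxy)-3-bromo-5-methoxybenzene | COc1cc(Br)cc(OCc2ccccc2)c1 | intermediate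
3 | (S)-epichlorohydrin [(S)-2-(chloromethyl)oxirane] | ClC[C@@H]1CO1 | starting material
4 | [3-(benzyloxy)-5-methoxyphenyl]magnesium bromide | COc1cc([Mg]Br)cc(OCc2ccccc2)c1 | intermediate
5 | (S)-1-[3-(benzyloxy)-5-methoxyphenyl]-3-chloropropan-2-ol | COc1cc(C[C@H](O)CCl)cc(OCc2ccccc2)c1 | intermediate
6 | (S)-2-[3-(benzyloxy)-5-methoxybenzyl]oxirane | COc1cc(C[C@H]2CO2)cc(OCc3ccccc3)c1 | intermediate
7 | (S)-2-[3-(benzyloxy)-5-methoxybenzyl]oxetane | COc1cc(C[C@H]2CCO2)cc(OCc3ccccc3)c1 | intermediate
8 | (S)-1-chloroheptan-2-ol | CCCCC[C@H](O)CCl | intermediate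
9 | (S)-2-pentyloxirane [(S)-1,2-epoxyheptane] | CCCCC[C@H]1CO1 | intermediate
10 | (S)-non-1-yn-4-ol | CCCCC[C@H](O)CC#C | intermediate
11 | (S)-4-(benzyloxy)non-1-yne | CCCCC[C@H](OCc1ccccc1)CC#C | intermediate
12 | lithium (S)-4-(benzyloxy)non-1-yn-1-ide | CCCCC[C@H](OCc1ccccc1)CC#C[Li] | intermediate
13 | (2R,8S)-8-(benzyloxy)-1-[3-(benzyloxy)-5-methoxyphenyl]tridec-5-yn-2-ol | CCCCC[C@H](OCc1ccccc1)CC#CCC[C@H](Cc1cc(OCc2ccccc2)cc(OC)c1)O | intermediate
14 | (2R,8S)-8-(benzyloxy)-1-[3-(benzyloxy)-5-methoxyphenyl]tridec-5-yn-2-yl acetate | CCCCC[C@H](OCc1ccccc1)CC#CCC[C@H](Cc1cc(OCc2ccccc2)cc(OC)c1)OC(C)=O | intermediate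
15 | (2R,8S)-8-hydroxy-1-(3-hydroxy-5-methoxyphenyl)tridecan-2-yl acetate | CCCCC[C@H](O)CCCCC[C@H](Cc1cc(O)cc(OC)c1)OC(C)=O | target

**Count and risks**
Total steps: 9. Longest linear sequence: 6 steps (steps 1, 2, 3, 7, 8, 9, or equally 4, 5, 6, 7, 8, 9).

Steps most likely to fail:

Step 7. The Lewis acid may divert the oxetane before the acetylide attacks: the electron-rich dialkoxyaryl ring can close onto the activated C4 in a Friedel–Crafts sense, or the oxetane can oligomerise. The fallback replaces the polar union by olefin cross-metathesis and hydrogenation, which needs neither Lewis acid nor oxetane. It sets out from epoxides 6 and 9 and comes back at 15. Epoxide 6 is opened with vinylmagnesium bromide and catalytic CuI (THF, −30 °C) to (R)-1-[3-(benzyloxy)-5-methoxyphenyl]pent-4-en-2-ol F1, which is acetylated (Ac2O, pyridine, DMAP) to (R)-1-[3-(benzyloxy)-5-methoxyphenyl]pent-4-en-2-yl acetate F2. Epoxide 9 is opened with allylmagnesium bromide and catalytic CuI to (S)-dec-1-en-5-ol F3. Cross-metathesis of F2 with an excess of F3 (Grubbs second-generation catalyst, CH2Cl2, 40 °C) should give (2R,8S)-1-[3-(benzyloxy)-5-methoxyphenyl]-8-hydroxytridec-4-en-2-yl acetate F4 as an E/Z mixture (E isomer drawn). Hydrogenation over Pd/C saturates the alkene, so both isomers converge, cleaves the aryl benzyl ether and returns to the route at 15.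

Step 3. Under hot alkoxide the epoxide may isomerise by benzylic deprotonation and β-elimination to a cinnamyl-type alkoxide faster than the ylide attacks, or the oxetane may be expanded further to the oxolane. The fallback builds the oxetane by 4-exo-tet etherification of a 1,3-diol monosulfonate. It sets out from 6 and comes back at 7. Epoxide 6 is opened at its CH2 with (isopropoxydimethylsilyl)methylmagnesium chloride and catalytic CuI to (S)-1-[3-(benzyloxy)-5-methoxyphenyl]-4-[dimethyl(propan-2-yloxy)silyl]butan-2-ol F5. Tamao oxidation (H2O2, KF, KHCO3, THF/MeOH) gives (S)-4-[3-(benzyloxy)-5-methoxyphenyl]butane-1,3-diol F6. Selective sulfonylation of the primary hydroxyl (TsCl, pyridine, 0 °C) gives (S)-4-[3-(benzyloxy)-5-methoxyphenyl]-3-hydroxybutyl 4-methylbenzenesulfonate F7, and t-BuOK in THF closes it to oxetane 7 with C2 untouched.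

Step 9. Hydrogenolysis of the secondary alkyl benzyl ether may stall through catalyst deactivation once the alkyne and the aryl benzyl ether have reacted. The fallback removes the last benzyl group by Lewis-acid cleavage. It sets out from 14 and comes back at 15. Hydrogenation is run only as far as alkyne saturation and loss of the aryl benzyl group, to (2R,8S)-8-(benzyloxy)-1-(3-hydroxy-5-methoxyphenyl)tridecan-2-yl acetate F8. The remaining ether is then cleaved with BCl3 and pentamethylbenzene as cation scavenger (CH2Cl2, −78 °C), conditions under which the acetate and the aryl methyl ether should persist, to give 15.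

Further compounds
F1 | step 7 | (R)-1-[3-(benzyloxy)-5-methoxyphenyl]pent-4-en-2-ol | C=CC[C@H](Cc1cc(OCc2ccccc2)cc(OC)c1)O
F2 | step 7 | (R)-1-[3-(benzyloxy)-5-methoxyphenyl]pent-4-en-2-yl acetate | C=CC[C@H](Cc1cc(OCc2ccccc2)cc(OC)c1)OC(C)=O
F3 | step 7 | (S)-dec-1-en-5-ol | CCCCC[C@H](O)CCC=C
F4 | step 7 | (2R,4E,8S)-1-[3-(benzyloxy)-5-methoxyphenyl]-8-hydroxytridec-4-en-2-yl acetate | CCCCC[C@H](O)CC/C=C/C[C@H](Cc1cc(OCc2ccccc2)cc(OC)c1)OC(C)=O
F5 | step 3 | (S)-1-[3-(benzyloxy)-5-methoxyphenyl]-4-[dimethyl(propan-2-yloxy)silyl]butan-2-ol | COc1cc(C[C@H](O)CC[Si](C)(C)OC(C)C)cc(OCc2ccccc2)c1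
F6 | step 3 | (S)-4-[3-(benzyloxy)-5-methoxyphenyl]butane-1,3-diol | COc1cc(C[C@H](O)CCO)cc(OCc2ccccc2)c1
F7 | step 3 | (S)-4-[3-(benzyloxy)-5-methoxyphenyl]-3-hydroxybutyl 4-methylbenzenesulfonate | COc1cc(C[C@H](O)CCOS(=O)(=O)c2ccc(C)cc2)cc(OCc3ccccc3)c1
F8 | step 9 | (2R,8S)-8-(benzyloxy)-1-(3-hydroxy-5-methoxyphenyl)tridecan-2-yl acetate | CCCCC[C@H](OCc1ccccc1)CCCCC[C@H](Cc1cc(O)cc(OC)c1)OC(C)=O
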